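**Retrosynthetic overview**
1. Thelephenol 17 ⇐ 16 by global deprotection; 16 ⇐ 15 by ortho-bromination of ring A (the two ring B bromines are bought in).
2. 15 ⇐ 13 by isoaromatisation: ring A is generated from a cross-conjugated 6-benzylidene-cyclohex-2-enone, not bought as an arene.
3. 13 ⇐ 6 + 8: an intermolecular aldol addition, then dehydration, joins C6 of the enone to the aldehyde carbon, which becomes the CH2 bridge.
4. 6 ⇐ 4 (Saegusa–Ito oxidation) ⇐ 1; 8 ⇐ 7 (MOM protection).
5. Ring order: ring B is aromatic from the start (7); the carbocycle of ring A is present from 1 and is aromatised only at step 9.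

Assumption: thelephenol has no stereocentre and no stereogenic double bond, so there is no enantiomer to select; stereocentres in intermediates are racemic and are all erased by step 9.

**Route**

Step 1
Reactants: 1 ethyl 1,4-dioxaspiro[4.5]decane-8-carboxylate
Product: 2 (1,4-dioxaspiro[4.5]decan-8-yl)methanol
Conditions: LiAlH4 (1.0 equiv), THF, 0 °C to rt; then H2O work-up
Reagents that add atoms: none
Why: LiAlH4 ester reduction gives the primary alcohol while the dioxolane keeps the ketone away from hydride, and no stereocentre is created.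

Step 2
Reactants: 2 (1,4-dioxaspiro[4.5]decan-8-yl)methanol
Product: 3 4-(hydroxymethyl)cyclohexan-1-one
Conditions: 2 M HCl (aq), THF, rt
Reagents that add atoms: water, O
Why: Acid-catalysed ketal hydrolysis (acetal deprotection) is driven by the large excess of water and gives the achiral keto alcohol.

Step 3
Reactants: 3 4-(hydroxymethyl)cyclohexan-1-one
Product: 4 4-[(tert-butyldimethylsilyloxy)methyl]cyclohexan-1-one
Conditions: TBSCl, imidazole, CH2Cl2, 0 °C to rt
Reagents that add atoms: tert-butyldimethylsilyl chloride (TBSCl), CC(C)(C)[Si](C)(C)Cl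
Why: Imidazole-promoted silyl ether formation protects the only hydroxyl group against the strong bases used later, and no stereocentre is formed.

Step 4
Reactants: 4 4-[(tert-butyldimethylsilyloxy)methyl]cyclohexan-1-one
Product: 5 tert-butyldimethyl{[4-(trimethylsilyloxy)cyclohex-3-en-1-yl]methoxy}silane (racemic)
Conditions: TMSOTf, Et3N, CH2Cl2, 0 °C
Reagents that add atoms: trimethylsilyl trifluoromethanesulfonate (TMSOTf), C[Si](C)(C)OS(=O)(=O)C(F)(F)F
Why: Soft enolisation with O-silylation (silyl enol ether formation) of a symmetric ketone can give only one regioisomer, and the stereocentre that appears at C4 by desymmetrisation is racemic and is removed at step 9.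

Step 5
Reactants: 5 tert-butyldimethyl{[4-(trimethylsilyloxy)cyclohex-3-en-1-yl]methoxy}silane
Product: 6 4-[(tert-butyldimethylsilyloxy)methyl]cyclohex-2-en-1-one (racemic)
Conditions: Pd(OAc)2 (1.05 equiv), MeCN, rt
Reagents that add atoms: none
Why: Saegusa–Ito oxidation, in which the enol ether is transferred to divalent palladium and the palladium enolate undergoes β-hydride elimination, installs the C2=C3 double bond regiospecifically while C4 stays racemic.

Step 6
Reactants: 7 3,5-dibromo-4-hydroxybenzaldehyde
Product: 8 3,5-dibromo-4-(methoxymethoxy)benzaldehyde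
Conditions: MOMCl, i-Pr2NEt, CH2Cl2, 0 °C to rt
Reagents that add atoms: chloromethyl methyl ether (MOMCl), COCCl
Why: Williamson-type O-alkylation (MOM acetal protection) of the acidic phenol is fast with the very reactive chloromethyl ether and removes the proton that would quench the enolate in step 7.

Step 7
Reactants: 6 4-[(tert-butyldimethylsilyloxy)methyl]cyclohex-2-en-1-one; 8 3,5-dibromo-4-(methoxymethoxy)benzaldehyde
Product: 11 6-{[3,5-dibromo-4-(methoxymethoxy)phenyl](hydroxy)methyl}-4-[(tert-butyldimethylsilyloxy)methyl]cyclohex-2-en-1-one (mixture of racemic diastereomers), via lithium dienolate 9 (not isolated), via lithium aldolate 10 (not isolated)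
Conditions: 6 (1.15 equiv), LiN(i-Pr)2 (LDA, 1.1 equiv), THF, −78 °C; then 8 (1.0 equiv), −78 °C; AcOH quench at −78 °C
Reagents that add atoms: none
Why: Kinetic deprotonation of the enone at C6 by the hindered amide gives the cross-conjugated dienolate, which undergoes a crossed intermolecular aldol addition to the non-enolisable, electron-poor aldehyde to form the C6–CH(Ar) bond; the two new stereocentres (C6 and the carbinol carbon) form unselectively and are erased in steps 8 and 9.

Step 8
Reactants: 11 6-{[3,5-dibromo-4-(methoxymethoxy)phenyl](hydroxy)methyl}-4-[(tert-butyldimethylsilyloxy)methyl]cyclohex-2-en-1-one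
Product: 13 (E)-6-[3,5-dibromo-4-(methoxymethoxy)benzylidene]-4-[(tert-butyldimethylsilyloxy)methyl]cyclohex-2-en-1-one (racemic), via mesylate 12 (not isolated)
Conditions: MsCl, Et3N, CH2Cl2, 0 °C; then DBU, 0 °C to rt
Reagents that add atoms: none
Why: Mesylation followed by E1cB β-elimination (completing the aldol condensation) gives the conjugated benzylidene enone, the E isomer being favoured thermodynamically with the aryl group anti to the carbonyl, and this geometry is lost at step 9 anyway.

Step 9
Reactants: 13 (E)-6-[3,5-dibromo-4-(methoxymethoxy)benzylidene]-4-[(tert-butyldimethylsilyloxy)methyl]cyclohex-2-en-1-one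
Product: 15 2-[3,5-dibromo-4-(methoxymethoxy)benzyl]-4-[(tert-butyldimethylsilyloxy)methyl]phenol, via potassium phenoxide 14 (not isolated)
Conditions: KOt-Bu (1.5 equiv), THF/t-BuOH, 0 °C to rt; AcOH quench
Reagents that add atoms: none
Why: Base-mediated isoaromatisation (prototropic double-bond migration) proceeds by γ-deprotonation at C4 to a trienolate, loss of the C5 proton with aromatisation and protonation of the benzylic carbanion by t-BuOH, and the gain of aromatic stabilisation makes it irreversible and erases the last stereocentre (C4).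

Step 10
Reactants: 15 2-[3,5-dibromo-4-(methoxymethoxy)benzyl]-4-[(tert-butyldimethylsilyloxy)methyl]phenol
Product: 16 2-bromo-6-[3,5-dibromo-4-(methoxymethoxy)benzyl]-4-[(tert-butyldimethylsilyloxy)methyl]phenol
Conditions: NBS (1.05 equiv), i-Pr2NH (10 mol %), CH2Cl2, 0 °C
Reagents that add atoms: N-bromosuccinimide (NBS), O=C1CCC(=O)N1Br
Why: Electrophilic aromatic bromination (amine-catalysed ortho-bromination of a phenol by NBS) can only occur at the single free position ortho to the free hydroxyl of ring A, since ring B is fully blocked and deactivated.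

Step 11
Reactants: 16 2-bromo-6-[3,5-dibromo-4-(methoxymethoxy)benzyl]-4-[(tert-butyldimethylsilyloxy)methyl]phenol
Product: 17 thelephenol, 2-bromo-6-(3,5-dibromo-4-hydroxybenzyl)-4-(hydroxymethyl)phenol
Conditions: 3 M H2SO4 (aq)/THF 1:1, 45 °C
Reagents that add atoms: none
Why: Acid-catalysed hydrolysis (global deprotection of the silyl ether and the MOM acetal) in a water-rich medium with a non-nucleophilic counter-ion frees both hydroxyl groups, and any benzylic cation formed from the p-hydroxybenzyl alcohol is recaptured by water to give the same alcohol.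

**Compound list**
1 | ethyl 1,4-dioxaspiro[4.5]decane-8-carboxylate | CCOC(=O)C1CCC2(CC1)OCCO2 | starting material
2 | (1,4-dioxaspiro[4.5]decan-8-yl)methanol | OCC1CCC2(CC1)OCCO2 | intermediate
3 | 4-(hydroxymethyl)cyclohexan-1-one | O=C1CCC(CO)CC1 | intermediate
4 | 4-[(tert-butyldimethylsilyloxy)methyl]cyclohexan-1-one | O=C1CCC(CO[Si](C)(C)C(C)(C)C)CC1 | intermediate
5 | tert-butyldimethyl{[4-(trimethylsilyloxy)cyclohex-3-en-1-yl]methoxy}silane (racemic) | C[Si](C)(C)OC1=CCC(CO[Si](C)(C)C(C)(C)C)CC1 | intermediate
6 | 4-[(tert-butyldimethylsilyloxy)methyl]cyclohex-2-en-1-one (racemic) | O=C1C=CC(CO[Si](C)(C)C(C)(C)C)CC1 | intermediate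
7 | 3,5-dibromo-4-hydroxybenzaldehyde | O=Cc1cc(Br)c(O)c(Br)c1 | starting material
8 | 3,5-dibromo-4-(methoxymethoxy)benzaldehyde | COCOc1c(Br)cc(C=O)cc1Br | intermediate
9 | lithium 4-[(tert-butyldimethylsilyloxy)methyl]cyclohexa-1,5-dien-1-olate (racemic, not isolated) | [Li+].[O-]C1=CCC(CO[Si](C)(C)C(C)(C)C)C=C1 | intermediate
10 | lithium [3,5-dibromo-4-(methoxymethoxy)phenyl]{5-[(tert-butyldimethylsilyloxy)methyl]-2-oxocyclohex-3-en-1-yl}methanolate (diastereomer mixture, not isolated) | [Li+].[O-]C(c1cc(Br)c(OCOC)c(Br)c1)C1CC(CO[Si](C)(C)C(C)(C)C)C=CC1=O | intermediate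
11 | 6-{[3,5-dibromo-4-(methoxymethoxy)phenyl](hydroxy)methyl}-4-[(tert-butyldimethylsilyloxy)methyl]cyclohex-2-en-1-one (mixture of racemic diastereomers) | OC(c1cc(Br)c(OCOC)c(Br)c1)C1CC(CO[Si](C)(C)C(C)(C)C)C=CC1=O | intermediate
12 | [3,5-dibromo-4-(methoxymethoxy)phenyl]{5-[(tert-butyldimethylsilyloxy)methyl]-2-oxocyclohex-3-en-1-yl}methyl methanesulfonate (diastereomer mixture, not isolated) | CS(=O)(=O)OC(c1cc(Br)c(OCOC)c(Br)c1)C1CC(CO[Si](C)(C)C(C)(C)C)C=CC1=O | intermediate
13 | (E)-6-[3,5-dibromo-4-(methoxymethoxy)benzylidene]-4-[(tert-butyldimethylsilyloxy)methyl]cyclohex-2-en-1-one (racemic) | O=C1C=CC(CO[Si](C)(C)C(C)(C)C)C/C1=C\c2cc(Br)c(OCOC)c(Br)c2 | intermediate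
14 | potassium 2-[3,5-dibromo-4-(methoxymethoxy)benzyl]-4-[(tert-butyldimethylsilyloxy)methyl]phenolate (not isolated) | [K+].[O-]c1ccc(CO[Si](C)(C)C(C)(C)C)cc1Cc1cc(Br)c(OCOC)c(Br)c1 | intermediate
15 | 2-[3,5-dibromo-4-(methoxymethoxy)benzyl]-4-[(tert-butyldimethylsilyloxy)methyl]phenol | Oc1ccc(CO[Si](C)(C)C(C)(C)C)cc1Cc1cc(Br)c(OCOC)c(Br)c1 | intermediate
16 | 2-bromo-6-[3,5-dibromo-4-(methoxymethoxy)benzyl]-4-[(tert-butyldimethylsilyloxy)methyl]phenol | Oc1c(Br)cc(CO[Si](C)(C)C(C)(C)C)cc1Cc1cc(Br)c(OCOC)c(Br)c1 | intermediate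
17 | thelephenol, 2-bromo-6-(3,5-dibromo-4-hydroxybenzyl)-4-(hydroxymethyl)phenol | OCc1cc(Br)c(O)c(Cc2cc(Br)c(O)c(Br)c2)c1 | target

**Totals and risks**

Total step count: 11. Longest linear sequence: 10 steps (1 to 17 through steps 1–5 and 7–11); step 6 is a one-step side branch.

The three steps most likely to fail:

Step 7 (aldol addition). The cross-conjugated dienolate 9 can add in Michael fashion to unreacted enone 6, and the aldolate 10 can revert by retro-aldol before the quench. The fallback sets out from 4 (with 8) and comes back at 13. It runs the aldol before the ring is unsaturated. The saturated ketone 4 is deprotonated with LiN(i-Pr)2 in THF at −78 °C and added to 8 to give the β-hydroxy ketone F1. This is converted with MsCl and Et3N into the mesylate F2 and eliminated with DBU to the (E)-2-arylidene ketone F3. F3 has α-protons only at C6, so LiN(i-Pr)2 and Me3SiCl at −78 °C give the cross-conjugated trimethylsilyl dienol ether F4. Saegusa–Ito oxidation of F4 with Pd(OAc)2 in MeCN then introduces the ring double bond and gives 13.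

Step 9 (isoaromatisation). The trienolate formed by KOt-Bu may add to unreacted dienone 13 and give Michael oligomers, or the strong base may attack the silyl ether. The fallback sets out from 13 and comes back at 15. It leaves carbanion chemistry altogether and moves the double bond by a metal hydride chain walk under neutral, aprotic conditions: RuHCl(CO)(PPh3)3 (5 mol %) in toluene at 100 °C. The Ru–H adds across the exocyclic C=C and β-hydride elimination towards C5 gives a cyclohexa-2,5-dienone bearing H at C4, which tautomerises to phenol 15. No new compound is made on this detour (F0).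

Step 11 (global acid deprotection). The p-hydroxybenzyl alcohol can ionise under the acid needed for the MOM group and give ethers or oligomers. The fallback sets out from 16 and comes back at 17. It moves the acid step to a stage where the benzylic carbon is an aldehyde and makes the alcohol last by a mild hydride reduction. Bu4NF buffered with AcOH in THF removes the silyl group to give the benzylic alcohol F5. MnO2 in CH2Cl2 oxidises this to the aldehyde F6. HCl in MeOH at 50 °C then cleaves the MOM ether on this acid-stable substrate to give the bisphenol aldehyde F7. NaBH4 in MeOH/THF at 0 °C reduces F7 to 17.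

**Further compounds**
F1 | step 7 | 2-{[3,5-dibromo-4-(methoxymethoxy)phenyl](hydroxy)methyl}-4-[(tert-butyldimethylsilyloxy)methyl]cyclohexan-1-one (diastereomer mixture) | OC(c1cc(Br)c(OCOC)c(Br)c1)C1CC(CO[Si](C)(C)C(C)(C)C)CCC1=O
F2 | step 7 | [3,5-dibromo-4-(methoxymethoxy)phenyl]{5-[(tert-butyldimethylsilyloxy)methyl]-2-oxocyclohexyl}methyl methanesulfonate (diastereomer mixture) | CS(=O)(=O)OC(c1cc(Br)c(OCOC)c(Br)c1)C1CC(CO[Si](C)(C)C(C)(C)C)CCC1=O
F3 | step 7 | (E)-2-[3,5-dibromo-4-(methoxymethoxy)benzylidene]-4-[(tert-butyldimethylsilyloxy)methyl]cyclohexan-1-one (racemic) | O=C1CCC(CO[Si](C)(C)C(C)(C)C)C/C1=C\c2cc(Br)c(OCOC)c(Br)c2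
F4 | step 7 | {[(6E)-6-[3,5-dibromo-4-(methoxymethoxy)benzylidene]-4-[(tert-butyldimethylsilyloxy)methyl]cyclohex-1-en-1-yl]oxy}trimethylsilane (racemic) | C[Si](C)(C)OC1=CCC(CO[Si](C)(C)C(C)(C)C)C/C1=C\c2cc(Br)c(OCOC)c(Br)c2
F0 | step 9 | none | none
F5 | step 11 | 2-bromo-6-[3,5-dibromo-4-(methoxymethoxy)benzyl]-4-(hydroxymethyl)phenol | OCc1cc(Br)c(O)c(Cc2cc(Br)c(OCOC)c(Br)c2)c1
F6 | step 11 | 3-bromo-5-[3,5-dibromo-4-(methoxymethoxy)benzyl]-4-hydroxybenzaldehyde | O=Cc1cc(Br)c(O)c(Cc2cc(Br)c(OCOC)c(Br)c2)c1
F7 | step 11 | 3-bromo-5-(3,5-dibromo-4-hydroxybenzyl)-4-hydroxybenzaldehyde | O=Cc1cc(Br)c(O)c(Cc2cc(Br)c(O)c(Br)c2)c1
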